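The vessel was a closed, stirred, isothermal flask of constant volume, charged and run as follows.

free monomer 0.020 M; initiator 10 mol%; time 20 s

    free monomer + initiator → living end + monomer in chains (k1 = 35 /M/s)
    free monomer + living end → monomer in chains + living end, rate k2*[living end]*[free monomer] (k2 = 56 /M/s)
    monomer in chains + living end → free monomer + living end, rate k3*[living end] as long as [monomer in chains] is above zero (k3 = 0.48 /s)
    living end → dead end A (k4 = 0.034 /s)
    initiator → spent initiator B (k5 = 2.0 × 10⁻⁵ /s)

* whether the average number of monomer units in a chain (chains begun, living or dead) reaches 4.0 by 20 s (no / yes)
* average number of monomer units in a chain (chains begun, living or dead) at 20 s

- the average divides the monomer in chains by the number of chains begun, living and dead together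
- run time (flask): 20 s

You asked for a quick number. I looked first for the concentration that sets the order of the rate, and it was [living end]. Growth and shedding both carry it, so net growth is the growth constant times [living end] times the excess of [free monomer] over a fixed level, pseudo-first-order in that excess. That level is the shedding constant over the growth constant, 0.00857 M, which I called the ceiling: the [free monomer] at which a living end adds a unit as fast as it sheds one, the field's equilibrium monomer concentration.

Initiator began chains at first at 0.700 /s, far faster than it went to spent initiator B and than living ends died. I therefore took the chains begun as the initiator charge, 0.00200 M, present from the start and dying exponentially. With [free monomer] down at the ceiling, the length would be 5.71. By the asked time, the growth constant times the time integral of [living end] came to 1.63, and the excess shrinks by the exponential of minus that. I committed to a length of 4.59, and on reaching the wanted length to yes.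

The forecast gave 4.7 and yes, “past 4.0 but short of the cap”.

The flask gave 4.72 at 20.0 s, and the answer on the wanted length was yes. It passed that length at 12.1 s, with 39.9 % of the free monomer reacted. At 20.0 s the flask held free monomer at 52.8 % of its charge, 1.23 times the ceiling, and monomer in chains was being made 1.23 times as fast as it was used up. At 200 s, with living end down to 2.35 × 10⁻⁶ M, free monomer stood at 44.6 % of its charge, 3.42 × 10⁻⁴ M above the ceiling.

The numbers were drawn at random within sensible limits; what happens was integrated by code.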